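**Strategy.** The route rests on disconnecting the C2–C3 bond of the 2,3-dihydrobenzofuran ring. The key step is an enantioselective cobalt-metalloradical C–H alkylation: a carbene radical generated at the future benzylic C3 (from an ortho-formyl group via its tosylhydrazone) abstracts the hydrogen five atoms away on the O–CH2 carbon of a 2-hydroxy-2-methylpropyl aryl ether, which the ring oxygen O1 activates, and the two carbons then join to close the dihydrofuran ring and set C2 in one operation. The precursor is an open-chain aryl ether aldehyde that already carries the complete butenolide, whose (R)-quaternary carbon is set by asymmetric phase-transfer benzylation of an α-acyloxy-β-keto ester followed by aldol condensation.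

Key step: step 9

Remark: compound 1 is taken as a catalogue compound, and for the two chiral catalysts (steps 6 and 9) the antipode that delivers the drawn configuration is used, its sense to be fixed in a pilot run.

**Step 1**
Reactants: 1 2-hydroxy-5-(hydroxymethyl)benzaldehyde; 2 2,2-dimethyloxirane
Product: 3 5-(hydroxymethyl)-2-(2-hydroxy-2-methylpropoxy)benzaldehyde
Conditions: K2CO3, DMF, 90 °C, sealed tube
Reagents that add atoms: none
Why: Phenol alkylation by epoxide ring opening; the phenoxide attacks the unhindered CH2 terminus (SN2) to give the primary aryl ether with a tertiary alcohol, while the benzylic alcohol is not deprotonated by carbonate.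

**Step 2**
Reactants: 3 5-(hydroxymethyl)-2-(2-hydroxy-2-methylpropoxy)benzaldehyde
Product: 4 5-(bromomethyl)-2-(2-hydroxy-2-methylpropoxy)benzaldehyde
Conditions: PPh3, NBS, CH2Cl2, −20 °C → 0 °C
Reagents that add atoms: N-bromosuccinimide, O=C1CCC(=O)N1Br
Why: Appel-type bromination through an alkoxyphosphonium ion should convert only the primary benzylic alcohol, leaving the hindered tertiary alcohol and the aldehyde untouched (no phosphorus ylide is formed, so no olefination).

**Step 3**
Reactants: 5 1-[4-(benzyloxy)phenyl]ethan-1-one; 6 dimethyl carbonate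
Product: 7 methyl 3-[4-(benzyloxy)phenyl]-3-oxopropanoate
Conditions: NaH, THF, reflux; then aq. HCl
Reagents that add atoms: none
Why: Claisen condensation of the ketone enolate with dimethyl carbonate, driven by deprotonation of the β-keto ester formed.

**Step 4**
Reactants: 7 methyl 3-[4-(benzyloxy)phenyl]-3-oxopropanoate
Product: 8 methyl 3-[4-(benzyloxy)phenyl]-2-bromo-3-oxopropanoate (racemic)
Conditions: NBS (1.0 equiv), p-TsOH·H2O (10 mol%), MeCN, 0 °C → rt
Reagents that add atoms: N-bromosuccinimide, O=C1CCC(=O)N1Br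
Why: Electrophilic α-halogenation of the enolisable 1,3-dicarbonyl compound; one equivalent of NBS should stop at the monobromide.

**Step 5**
Reactants: 8 methyl 3-[4-(benzyloxy)phenyl]-2-bromo-3-oxopropanoate; 9 (benzyloxy)acetic acid
Product: 10 methyl 2-{[(benzyloxy)acetyl]oxy}-3-[4-(benzyloxy)phenyl]-3-oxopropanoate (racemic, configurationally labile)
Conditions: KHCO3, DMF, rt
Reagents that add atoms: none
Why: SN2 displacement of the doubly activated secondary bromide by the carboxylate (α-acyloxylation of a β-keto ester) installs the future lactone C–O bond and the two-carbon glycolate unit.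

**Step 6**
Reactants: 10 methyl 2-{[(benzyloxy)acetyl]oxy}-3-[4-(benzyloxy)phenyl]-3-oxopropanoate; 4 5-(bromomethyl)-2-(2-hydroxy-2-methylpropoxy)benzaldehyde
Product: 11 methyl (2R)-2-{[(benzyloxy)acetyl]oxy}-3-[4-(benzyloxy)phenyl]-2-{[3-formyl-4-(2-hydroxy-2-methylpropoxy)phenyl]methyl}-3-oxopropanoate
Conditions: N-spiro C2-symmetric binaphthyl quaternary ammonium bromide with 3,4,5-trifluorophenyl groups (2 mol%), K2CO3 (powdered), toluene, −20 °C → 0 °C
Reagents that add atoms: none
Why: Asymmetric phase-transfer alkylation of an α-acyloxy-β-keto ester with a benzylic bromide; only the C2–H between the two carbonyl groups is acidic enough for carbonate, and the chiral ammonium ion pair shields one face of the enolate so that C-benzylation should set the quaternary centre as (R).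

**Step 7**
Reactants: 11 methyl (2R)-2-{[(benzyloxy)acetyl]oxy}-3-[4-(benzyloxy)phenyl]-2-{[3-formyl-4-(2-hydroxy-2-methylpropoxy)phenyl]methyl}-3-oxopropanoate
Product: 13 methyl (2R)-4-(benzyloxy)-3-[4-(benzyloxy)phenyl]-2-{[3-formyl-4-(2-hydroxy-2-methylpropoxy)phenyl]methyl}-5-oxo-2,5-dihydrofuran-2-carboxylate, via aldol adduct 12 (not isolated)
Conditions: DBU (1.5 equiv), MeCN, 0 °C → 40 °C
Reagents that add atoms: none
Why: Intramolecular aldol condensation of an α-acyloxy ketone (the annulation used for 3-alkoxy-4-aryl-furan-2(5H)-ones): the glycolate CH2 is now the only acidic site, adds 5-exo-trig to the aryl ketone and E1cB dehydration gives the butenolide without touching the quaternary centre.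

**Step 8**
Reactants: 13 methyl (2R)-4-(benzyloxy)-3-[4-(benzyloxy)phenyl]-2-{[3-formyl-4-(2-hydroxy-2-methylpropoxy)phenyl]methyl}-5-oxo-2,5-dihydrofuran-2-carboxylate
Product: 14 methyl (2R)-4-(benzyloxy)-3-[4-(benzyloxy)phenyl]-2-{[4-(2-hydroxy-2-methylpropoxy)-3-{(E)-[2-(4-methylbenzenesulfonyl)hydrazinylidene]methyl}phenyl]methyl}-5-oxo-2,5-dihydrofuran-2-carboxylate
Conditions: TsNHNH2 (1.05 equiv), MeOH–THF, rt
Reagents that add atoms: p-toluenesulfonohydrazide, Cc1ccc(S(=O)(=O)NN)cc1
Why: Condensation of the aryl aldehyde with the sulfonyl hydrazide gives the N-tosylhydrazone under neutral conditions that leave the lactone and esters intact.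

**Step 9**
Reactants: 14 methyl (2R)-4-(benzyloxy)-3-[4-(benzyloxy)phenyl]-2-{[4-(2-hydroxy-2-methylpropoxy)-3-{(E)-[2-(4-methylbenzenesulfonyl)hydrazinylidene]methyl}phenyl]methyl}-5-oxo-2,5-dihydrofuran-2-carboxylate
Product: 16 methyl (2R)-4-(benzyloxy)-3-[4-(benzyloxy)phenyl]-2-{[(2S)-2-(2-hydroxypropan-2-yl)-2,3-dihydro-1-benzofuran-5-yl]methyl}-5-oxo-2,5-dihydrofuran-2-carboxylate, via aryldiazomethane 15 (not isolated)
Conditions: [Co(3,5-DitBu-ChenPhyrin)] (divalent cobalt complex of a D2-symmetric chiral amidoporphyrin, 3 mol%), Cs2CO3 (2 equiv), toluene, 50 °C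
Reagents that add atoms: none
Why: Cs2CO3 converts the tosylhydrazone into aryldiazomethane 15 (Bamford–Stevens), which the divalent cobalt porphyrin metalloradical captures with loss of N2 to give an α-cobalt benzylic radical (a trivalent cobalt carbene radical) at the future C3; this radical abstracts one hydrogen from the O–CH2 carbon by 1,5-hydrogen atom transfer through a six-membered transition state, and the resulting α-aryloxyalkyl radical substitutes homolytically at the cobalt-bound benzylic carbon, forming the C3–C2 bond and releasing the catalyst. The closest known reaction types are the cobalt-porphyrin radical C–H alkylation of ortho-aminobenzaldehyde tosylhydrazones to 2-substituted indolines and the metalloporphyrin carbene C–H insertion of ortho-alkoxyaryl tosylhydrazones to 2,3-dihydrobenzofurans. The dihydrofuran ring closes in a 5-exo-tet radical substitution. The new C2 stereocentre is set in this C–C bond-forming step by the chiral amide-lined pocket of the porphyrin (catalyst control, the planar α-oxy radical making the step enantioconvergent), and the remote (R)-quaternary centre should have no influence. The step needs 1,5-abstraction at O–CH2 over carbene dimerisation, azine formation and O–H insertion: this CH2 is the only C–H five atoms from the carbene carbon and is weakened by the adjacent oxygen, the diazo compound is released slowly, and the radical, non-electrophilic carbene should not insert into the tertiary O–H or reach the remote benzyl ethers.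

**Step 10**
Reactants: 16 methyl (2R)-4-(benzyloxy)-3-[4-(benzyloxy)phenyl]-2-{[(2S)-2-(2-hydroxypropan-2-yl)-2,3-dihydro-1-benzofuran-5-yl]methyl}-5-oxo-2,5-dihydrofuran-2-carboxylate
Product: 17 methyl (2R)-4-hydroxy-3-(4-hydroxyphenyl)-2-{[(2S)-2-(2-hydroxypropan-2-yl)-2,3-dihydro-1-benzofuran-5-yl]methyl}-5-oxo-2,5-dihydrofuran-2-carboxylate
Conditions: H2 (1 atm), Pd/C (10 wt%), EtOAc–MeOH, rt
Reagents that add atoms: none
Why: Hydrogenolysis of the benzyl aryl ether and the benzyl enol ether; the tetrasubstituted butenolide alkene, the quaternary lactone C–O bond and the non-benzylic C2–O bond of the dihydrobenzofuran should survive.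

**Compound list**
1 | 2-hydroxy-5-(hydroxymethyl)benzaldehyde | O=Cc1cc(CO)ccc1O | starting material
2 | 2,2-dimethyloxirane | CC1(C)CO1 | starting material
3 | 5-(hydroxymethyl)-2-(2-hydroxy-2-methylpropoxy)benzaldehyde | O=Cc1cc(CO)ccc1OCC(C)(C)O | intermediate
4 | 5-(bromomethyl)-2-(2-hydroxy-2-methylpropoxy)benzaldehyde | O=Cc1cc(CBr)ccc1OCC(C)(C)O | intermediate
5 | 1-[4-(benzyloxy)phenyl]ethan-1-one | CC(=O)c1ccc(OCc2ccccc2)cc1 | starting material
6 | dimethyl carbonate | COC(=O)OC | starting material
7 | methyl 3-[4-(benzyloxy)phenyl]-3-oxopropanoate | COC(=O)CC(=O)c1ccc(OCc2ccccc2)cc1 | intermediate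
8 | methyl 3-[4-(benzyloxy)phenyl]-2-bromo-3-oxopropanoate (racemic) | COC(=O)C(Br)C(=O)c1ccc(OCc2ccccc2)cc1 | intermediate
9 | (benzyloxy)acetic acid | OC(=O)COCc1ccccc1 | starting material
10 | methyl 2-{[(benzyloxy)acetyl]oxy}-3-[4-(benzyloxy)phenyl]-3-oxopropanoate (racemic) | COC(=O)C(OC(=O)COCc1ccccc1)C(=O)c1ccc(OCc2ccccc2)cc1 | intermediate
11 | methyl (2R)-2-{[(benzyloxy)acetyl]oxy}-3-[4-(benzyloxy)phenyl]-2-{[3-formyl-4-(2-hydroxy-2-methylpropoxy)phenyl]methyl}-3-oxopropanoate | COC(=O)[C@](Cc1ccc(OCC(C)(C)O)c(C=O)c1)(OC(=O)COCc1ccccc1)C(=O)c1ccc(OCc2ccccc2)cc1 | intermediate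
12 | methyl (2R)-4-(benzyloxy)-3-[4-(benzyloxy)phenyl]-2-{[3-formyl-4-(2-hydroxy-2-methylpropoxy)phenyl]methyl}-3-hydroxy-5-oxooxolane-2-carboxylate (epimers at C3 and C4) | COC(=O)[C@]1(Cc2ccc(OCC(C)(C)O)c(C=O)c2)OC(=O)C(OCc2ccccc2)C1(O)c1ccc(OCc2ccccc2)cc1 | intermediate
13 | methyl (2R)-4-(benzyloxy)-3-[4-(benzyloxy)phenyl]-2-{[3-formyl-4-(2-hydroxy-2-methylpropoxy)phenyl]methyl}-5-oxo-2,5-dihydrofuran-2-carboxylate | COC(=O)[C@]1(Cc2ccc(OCC(C)(C)O)c(C=O)c2)OC(=O)C(OCc2ccccc2)=C1c1ccc(OCc2ccccc2)cc1 | intermediate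
14 | (E)-N-tosylhydrazone of 13 | COC(=O)[C@]1(Cc2ccc(OCC(C)(C)O)c(/C=N/NS(=O)(=O)c3ccc(C)cc3)c2)OC(=O)C(OCc2ccccc2)=C1c1ccc(OCc2ccccc2)cc1 | intermediate
15 | methyl (2R)-4-(benzyloxy)-3-[4-(benzyloxy)phenyl]-2-{[3-(diazomethyl)-4-(2-hydroxy-2-methylpropoxy)phenyl]methyl}-5-oxo-2,5-dihydrofuran-2-carboxylate | COC(=O)[C@]1(Cc2ccc(OCC(C)(C)O)c(C=[N+]=[N-])c2)OC(=O)C(OCc2ccccc2)=C1c1ccc(OCc2ccccc2)cc1 | intermediate
16 | methyl (2R)-4-(benzyloxy)-3-[4-(benzyloxy)phenyl]-2-{[(2S)-2-(2-hydroxypropan-2-yl)-2,3-dihydro-1-benzofuran-5-yl]methyl}-5-oxo-2,5-dihydrofuran-2-carboxylate | COC(=O)[C@]1(Cc2ccc3c(c2)C[C@@H](C(C)(C)O)O3)OC(=O)C(OCc2ccccc2)=C1c1ccc(OCc2ccccc2)cc1 | intermediate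
17 | methyl (2R)-4-hydroxy-3-(4-hydroxyphenyl)-2-{[(2S)-2-(2-hydroxypropan-2-yl)-2,3-dihydro-1-benzofuran-5-yl]methyl}-5-oxo-2,5-dihydrofuran-2-carboxylate | COC(=O)[C@]1(Cc2ccc3c(c2)C[C@@H](C(C)(C)O)O3)OC(=O)C(O)=C1c1ccc(O)cc1 | target

**Step count.** Total: 10 steps. Longest linear sequence: 8 steps (5 → 7 → 8 → 10 → 11 → 13 → 14 → 16 → 17, steps 3 to 10).

**Steps most likely to fail**

1. Step 9 (key step). Hydrogen abstraction from the non-benzylic α-aryloxy C–H may be slow, so that carbene dimerisation and azine formation take over, or the catalyst may control the C2 configuration poorly on this oxygen-tethered substrate. The fallback keeps the C3–C2 ring closure but moves it to the fragment stage with classical chemistry; it sets out from 1 and comes back at 16. Compound 1 and chloroacetone (K2CO3, acetone, reflux) should undergo O-alkylation followed by intramolecular aldol condensation (Rap–Stoermer reaction, closing C3–C2) to give 1-[5-(hydroxymethyl)-1-benzofuran-2-yl]ethan-1-one F1. Excess MeMgBr in THF should convert it into 2-[5-(hydroxymethyl)-1-benzofuran-2-yl]propan-2-ol F2. Asymmetric hydrogenation of the furan C2=C3 bond with a ruthenium bis(N-heterocyclic carbene) catalyst made from [Ru(cod)(2-methylallyl)2], the chiral imidazolinium salt SINpEt·HBF4 and KOtBu under H2 should give 2-[(2S)-5-(hydroxymethyl)-2,3-dihydro-1-benzofuran-2-yl]propan-2-ol F3. PPh3/NBS should give 2-[(2S)-5-(bromomethyl)-2,3-dihydro-1-benzofuran-2-yl]propan-2-ol F4, which alkylates 10 under the conditions of step 6 to methyl (2R)-2-{[(benzyloxy)acetyl]oxy}-3-[4-(benzyloxy)phenyl]-2-{[(2S)-2-(2-hydroxypropan-2-yl)-2,3-dihydro-1-benzofuran-5-yl]methyl}-3-oxopropanoate F5. DBU in MeCN (as in step 7) then closes the butenolide to 16.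

2. Step 6. Enantiofacial discrimination may erode with the small methyl ester (tert-butyl esters are the best-behaved substrates of this reaction), and some O-alkylation may occur. The fallback replaces asymmetric catalysis by resolution; it sets out from 10 and 4 and comes back at 13. Benzylation with Bu4NBr and K2CO3 in toluene should give racemic methyl 2-{[(benzyloxy)acetyl]oxy}-3-[4-(benzyloxy)phenyl]-2-{[3-formyl-4-(2-hydroxy-2-methylpropoxy)phenyl]methyl}-3-oxopropanoate F6. DBU then gives the racemic butenolide aldehyde F7, which is resolved by preparative chromatography on a chiral stationary phase into 13 and its (2S)-enantiomer F8, which is discarded.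

3. Step 7. Under equilibrating conditions the glycolate enolate may attack the neighbouring methyl ester (Dieckmann closure to a tetronic acid) instead of the aryl ketone. The fallback separates addition from elimination; it sets out from 11 and comes back at 13. Kinetic enolisation with LiHMDS (2.1 equiv, THF, −78 °C) should favour addition to the more electrophilic ketone, and the aldol adduct 12 is isolated after a cold AcOH quench. It is then dehydrated in a separate operation through its mesylate (MsCl, Et3N, CH2Cl2, 0 °C) to 13.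

**Further compounds**
F1 | step 9 | 1-[5-(hydroxymethyl)-1-benzofuran-2-yl]ethan-1-one | CC(=O)c1cc2cc(CO)ccc2o1
F2 | step 9 | 2-[5-(hydroxymethyl)-1-benzofuran-2-yl]propan-2-ol | CC(C)(O)c1cc2cc(CO)ccc2o1
F3 | step 9 | 2-[(2S)-5-(hydroxymethyl)-2,3-dihydro-1-benzofuran-2-yl]propan-2-ol | OCc1ccc2c(c1)C[C@@H](C(C)(C)O)O2
F4 | step 9 | 2-[(2S)-5-(bromomethyl)-2,3-dihydro-1-benzofuran-2-yl]propan-2-ol | BrCc1ccc2c(c1)C[C@@H](C(C)(C)O)O2
F5 | step 9 | methyl (2R)-2-{[(benzyloxy)acetyl]oxy}-3-[4-(benzyloxy)phenyl]-2-{[(2S)-2-(2-hydroxypropan-2-yl)-2,3-dihydro-1-benzofuran-5-yl]methyl}-3-oxopropanoate | COC(=O)[C@](Cc1ccc2c(c1)C[C@@H](C(C)(C)O)O2)(OC(=O)COCc1ccccc1)C(=O)c1ccc(OCc2ccccc2)cc1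
F6 | step 6 | racemic methyl 2-{[(benzyloxy)acetyl]oxy}-3-[4-(benzyloxy)phenyl]-2-{[3-formyl-4-(2-hydroxy-2-methylpropoxy)phenyl]methyl}-3-oxopropanoate | COC(=O)C(Cc1ccc(OCC(C)(C)O)c(C=O)c1)(OC(=O)COCc1ccccc1)C(=O)c1ccc(OCc2ccccc2)cc1
F7 | step 6 | racemic methyl 4-(benzyloxy)-3-[4-(benzyloxy)phenyl]-2-{[3-formyl-4-(2-hydroxy-2-methylpropoxy)phenyl]methyl}-5-oxo-2,5-dihydrofuran-2-carboxylate | COC(=O)C1(Cc2ccc(OCC(C)(C)O)c(C=O)c2)OC(=O)C(OCc2ccccc2)=C1c1ccc(OCc2ccccc2)cc1
F8 | step 6 | methyl (2S)-4-(benzyloxy)-3-[4-(benzyloxy)phenyl]-2-{[3-formyl-4-(2-hydroxy-2-methylpropoxy)phenyl]methyl}-5-oxo-2,5-dihydrofuran-2-carboxylate | COC(=O)[C@@]1(Cc2ccc(OCC(C)(C)O)c(C=O)c2)OC(=O)C(OCc2ccccc2)=C1c1ccc(OCc2ccccc2)cc1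
F0 | step 7 | none | none
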